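**Retrosynthetic overview** (cembrane numbering throughout)
1. The plan rests on the only ring olefin, the Z-trisubstituted C7=C8 (methyl on C8) of the 14-membered carbocycle C1–C14. It lies between two plain CH2CH2 spans (C5–C6, C9–C10), opposite the oxepan-2-one bridge C1–C15–C17(=O)–O–C12–C13–C14.
2. The 14-membered ring is formed last. It is closed at C7=C8 by stereoretentive ring-closing metathesis of a C7 vinyl group with a preset (Z)-but-2-en-2-yl end on C8. C16 follows by lactone-enolate methylenation, then deprotection.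
3. The oxepanone is formed first, by invertive 7-exo opening of an (11S,12S)-epoxide at C12 by the C17 acid. The Z-butenyl end is attached afterwards by Negishi coupling of a C9 alkylzinc, so no C8 olefin can trap the activated epoxide and no hydroboration has to spare the C7 vinyl group.
4. C1 is set by a copper-catalysed asymmetric conjugate addition that joins fragment R (C9–C14) to enoate fragment L (C1–C7, C15, C17).
5. C3 and C4 come from a Sharpless kinetic resolution of an isopropenyl carbinol followed by allyl-Grignard opening. The E C11=C12 olefin comes from alkyne carboalumination.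

Key step: step 17

Assumption: the ferrocenyl diphosphine/CuBr catalyst of step 11 is taken to deliver the alkyl group to the enoate face that gives (1R). If the sense proves opposite, the mirror-image ligand is used.

Step 1
Reactants: 1 3-[(tert-butyldimethylsilyl)oxy]propanal; 2 isopropenylmagnesium bromide
Product: 3 (±)-5-[(tert-butyldimethylsilyl)oxy]-2-methylpent-1-en-3-ol
Conditions: THF, −78 → 0 °C; H2O quench
Reagents that add atoms: none
Why: Grignard 1,2-addition to an unhindered aldehyde builds C1–C5 with the C4 methyl, and the racemic C3 carbinol is resolved in step 2.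

Step 2
Reactants: 3 (±)-5-[(tert-butyldimethylsilyl)oxy]-2-methylpent-1-en-3-ol
Product: 4 (1R)-3-[(tert-butyldimethylsilyl)oxy]-1-[(2S)-2-methyloxiran-2-yl]propan-1-ol (3R,4S)
Conditions: Ti(OiPr)4 (0.15 equiv), D-(−)-diisopropyl tartrate (0.2 equiv), t-BuOOH (0.45 equiv), 4 Å MS, CH2Cl2, −20 °C
Reagents that add atoms: tert-butyl hydroperoxide, CC(C)(C)OO
Why: In this Sharpless kinetic resolution the D-(−)-tartrate catalyst should epoxidise only the fast-reacting (R)-carbinol, on the face that gives the erythro epoxy alcohol, which fixes C3 (R) and C4 (S) while the (S)-alcohol stays behind and is separated.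

Step 3
Reactants: 4 epoxy alcohol; 5 allylmagnesium bromide
Product: 6 (3R,4S)-1-[(tert-butyldimethylsilyl)oxy]-4-methyloct-7-ene-3,4-diol
Conditions: 5 (3 equiv), CuI (0.1 equiv), THF, −40 → 0 °C; H2O quench
Reagents that add atoms: none
Why: Copper-catalysed Grignard opening of the 2,2-disubstituted epoxide takes place at the free CH2 (C5), so C6, C7 and the vinyl terminus are added without touching C3 or C4.

Step 4
Reactants: 6 diol
Product: 7 tert-butyl{2-[(4R,5S)-5-(but-3-en-1-yl)-2,2,5-trimethyl-1,3-dioxolan-4-yl]ethoxy}dimethylsilane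
Conditions: Me2C(OMe)2, PPTS (cat.), CH2Cl2, rt
Reagents that add atoms: 2,2-dimethoxypropane, COC(C)(C)OC
Why: Acid-catalysed transketalisation masks the C3/C4 diol, so that C3–OH can never lactonise onto C17, and the primary silyl ether tolerates PPTS.

Step 5
Reactants: 7 silyl ether
Product: 8 2-[(4R,5S)-5-(but-3-en-1-yl)-2,2,5-trimethyl-1,3-dioxolan-4-yl]ethanol
Conditions: Bu4NF, THF, 0 °C → rt
Reagents that add atoms: none
Why: Fluoride desilylation frees the C1 alcohol and leaves the acetonide and the olefin untouched.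

Step 6
Reactants: 8 alcohol; 9 methyl (triphenylphosphoranylidene)acetate
Product: 11 methyl (2E)-4-[(4R,5S)-5-(but-3-en-1-yl)-2,2,5-trimethyl-1,3-dioxolan-4-yl]but-2-enoate, via aldehyde 10 (not isolated)
Conditions: Dess–Martin periodinane, 9 (2.5 equiv), CH2Cl2, rt
Reagents that add atoms: none
Why: One-pot Dess–Martin oxidation and Wittig olefination intercepts the elimination-prone β-alkoxy aldehyde under neutral conditions, and the stabilised ylide should give the E C15=C1 enoate.

Step 7
Reactants: 12 4-[(tert-butyldimethylsilyl)oxy]but-1-yne; 13 oxirane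
Product: 16 (3E)-6-[(tert-butyldimethylsilyl)oxy]-4-methylhex-3-en-1-ol, via alkenylalane 14 (not isolated), via lithium alanate 15 (not isolated)
Conditions: Me3Al (2.5 equiv), Cp2ZrCl2 (0.25 equiv), CH2Cl2, 0 °C → rt; switch to THF–hexane; n-BuLi, −78 → 0 °C; 13, 0 °C → rt; H2O quench
Reagents that add atoms: trimethylaluminium, C[Al](C)C
Why: Zirconium-catalysed syn carboalumination places the methyl on C12 and aluminium on C11, and the derived alanate opens oxirane with retention, which gives the E C11=C12 olefin with C10 and C9.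

Step 8
Reactants: 16 homoallylic alcohol
Product: 17 tert-butyl{[(3E)-6-chloro-3-methylhex-3-en-1-yl]oxy}dimethylsilane
Conditions: PPh3, N-chlorosuccinimide, CH2Cl2, 0 °C → rt
Reagents that add atoms: N-chlorosuccinimide, O=C1CCC(=O)N1Cl
Why: Appel-type chlorination turns C9–OH into a chloride that is inert to magnesium, peroxide, base and acid in the steps to come but can be exchanged for iodide later.

Step 9
Reactants: 17 chloro silyl ether
Product: 18 (3E)-6-chloro-3-methylhex-3-en-1-ol
Conditions: camphorsulfonic acid (cat.), MeOH, rt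
Reagents that add atoms: none
Why: Acid methanolysis removes the primary silyl ether without exposing the alkyl chloride to fluoride.

Step 10
Reactants: 18 chloro alcohol
Product: 19 (3E)-1-bromo-6-chloro-3-methylhex-3-ene
Conditions: CBr4, PPh3, CH2Cl2, 0 °C
Reagents that add atoms: tetrabromomethane, BrC(Br)(Br)Br
Why: The Appel bromination gives the C14 bromide, which inserts magnesium far faster than the C9 chloride.

Step 11
Reactants: 11 enoate; 19 bromo chloride
Product: 21 methyl (3R,6E)-9-chloro-6-methyl-3-{[(4R,5S)-5-(but-3-en-1-yl)-2,2,5-trimethyl-1,3-dioxolan-4-yl]methyl}non-6-enoate, via Grignard reagent 20 (not isolated)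
Conditions: 19, Mg, Et2O, rt; then 11, CuBr·SMe2 (5 mol %), (R)-1-[(Sp)-2-(diphenylphosphino)ferrocenyl]ethyldicyclohexylphosphine (6 mol %), t-BuOMe, −75 °C; H2O quench
Reagents that add atoms: none
Why: Copper-catalysed asymmetric conjugate addition of a linear Grignard reagent to an (E)-enoate with an unbranched γ-carbon forms C1–C14, and the chiral diphosphine selects the enoate face and so sets C1 (R) under catalyst control.

Step 12
Reactants: 21 ester
Product: 22 methyl (3R)-5-[(2S,3S)-3-(2-chloroethyl)-2-methyloxiran-2-yl]-3-{[(4R,5S)-5-(but-3-en-1-yl)-2,2,5-trimethyl-1,3-dioxolan-4-yl]methyl}pentanoate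
Conditions: ent-Shi ketone (1,2:4,5-di-O-isopropylidene-β-L-erythro-2,3-hexodiulo-2,6-pyranose, from L-sorbose, 0.3 equiv), 2KHSO5·KHSO4·K2SO4, K2CO3, Bu4NHSO4, MeCN–CH2(OMe)2/aq Na2B4O7–Na2EDTA, 0 °C
Reagents that add atoms: potassium peroxymonosulfate, [K+].[O-]S(=O)(=O)OO
Why: Shi epoxidation prefers the E-trisubstituted C11=C12 olefin to the monosubstituted C7 vinyl group, and the L-series ketone, mirror image of the one that gives (R,R)-epoxides, should set (11S,12S).

Step 13
Reactants: 22 epoxy ester
Product: 24 (4R,7R)-7-[(1S)-3-chloro-1-hydroxypropyl]-7-methyl-4-{[(4R,5S)-5-(but-3-en-1-yl)-2,2,5-trimethyl-1,3-dioxolan-4-yl]methyl}oxepan-2-one, via epoxy acid 23 (not isolated)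
Conditions: LiOH, THF–H2O, rt; KHSO4 to pH 4, extraction; then camphorsulfonic acid (0.2 equiv), CH2Cl2 (5 mM), 0 °C → rt
Reagents that add atoms: lithium hydroxide, [Li+].[OH-]
Why: Saponification and acid-catalysed epoxy-acid lactonisation let the C17 acid attack the better cation-stabilising tertiary C12 from the rear in a 7-exo-tet closure, which inverts C12 to R, keeps the C11–O bond (S) and meets no competing olefin at C8.

Step 14
Reactants: 24 hydroxy lactone
Product: 25 the C11 tert-butyldimethylsilyl ether of 24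
Conditions: t-BuMe2SiOTf, 2,6-lutidine, CH2Cl2, −20 → 0 °C
Reagents that add atoms: tert-butyldimethylsilyl trifluoromethanesulfonate, CC(C)(C)[Si](C)(C)OS(=O)(=O)C(F)(F)F
Why: The silyl triflate protects the hindered secondary C11–OH next to the quaternary C12, and the lutidine buffer spares the acetonide.

Step 15
Reactants: 25 chloride
Product: 26 the C9 iodide corresponding to 25
Conditions: NaI, acetone, reflux
Reagents that add atoms: sodium iodide, [Na+].[I-]
Why: Finkelstein exchange at the primary C9 gives the iodide needed for zinc insertion and is neutral towards lactone, silyl ether and acetonide.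

Step 16
Reactants: 26 iodide; 27 (Z)-2-bromobut-2-ene
Product: 29 (4R,7R)-7-[(1S,4Z)-1-{[tert-butyl(dimethyl)silyl]oxy}-4-methylhex-4-en-1-yl]-7-methyl-4-{[(4R,5S)-5-(but-3-en-1-yl)-2,2,5-trimethyl-1,3-dioxolan-4-yl]methyl}oxepan-2-one, via alkylzinc iodide 28 (not isolated)
Conditions: Zn dust, LiCl, THF, 40 °C; then 27, PdCl2(PPh3)2 (5 mol %), TMEDA, THF, 40 °C
Reagents that add atoms: none
Why: Negishi coupling of the primary alkylzinc with the alkenyl bromide forms C8–C9 with retention, so C9 ends up cis to the terminal methyl, and the zinc route tolerates the lactone and the C7 vinyl group that a hydroboration would consume.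

Step 17
Reactants: 29 diene lactone
Product: 30 (1R,3R,4S,7Z,11S,12R)-macrocyclic oxepanone, 3,4-O-isopropylidene, 11-O-tert-butyldimethylsilyl, still without C16
Conditions: Mo(N-2,6-iPr2C6H3)(CHCMe2Ph)(2,5-Me2C4H2N)(O-2,6-(2,4,6-iPr3C6H2)2C6H3) (10 mol %), toluene (1 mM), 100 torr, 22–35 °C, N2 glovebox
Reagents that add atoms: none
Why: The neophylidene of hexavalent molybdenum first exchanges with the unhindered C7 vinyl group, the C7 alkylidene then adds [2+2] to the C8 olefin with C8 at the β-position of the molybdacyclobutane, and cycloreversion releases the ring olefin and an ethylidene that turns over on the next vinyl group with loss of propene. The closest known reaction type is the kinetically controlled, stereoretentive macrocyclic ring-closing metathesis of a stereodefined trisubstituted olefin with a terminal olefin by monoaryloxide pyrrolide molybdenum alkylidenes. The 14-membered carbocycle closes by this intramolecular cycloaddition and cycloreversion between two chains that the oxepanone already holds 1,4-trans. No stereocentre is formed; the geometry follows because both α-substituents of the metallacycle (the C6 chain and the departing methyl) turn away from the large terphenoxide towards the imido ligand, so C6 takes the place of that methyl, cis to C9, which is Z. The step needs initiation at the vinyl group only, ring closure ahead of homocoupling, and no later isomerisation; these are served by the steric gap between the two olefins, by high dilution, and by pumping off propene so that ethylidene exchange cannot scramble the C8 olefin. Lactone, acetonide and silyl ether carry no protic or strongly coordinating site, so the catalyst should survive them.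

Step 18
Reactants: 30 macrocyclic lactone
Product: 32 15-[(dimethylamino)methyl] derivative of 30 (C15 epimers), via lithium enolate 31 (not isolated)
Conditions: LiN(iPr)2, THF, −78 °C; then CH2=NMe2+ I−, −78 °C → rt
Reagents that add atoms: dimethylmethyleneiminium iodide, C=[N+](C)C.[I-]
Why: C15 is the only enolisable position, so the lactone enolate undergoes a Mannich reaction with Eschenmoser's salt to add C16, and the C15 configuration is lost again in step 19.

Step 19
Reactants: 32 Mannich base
Product: 34 α-methylene lactone (C15=C16) still carrying acetonide and silyl ether, via ammonium iodide 33 (not isolated)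
Conditions: MeI, THF, rt; then aq NaHCO3/CH2Cl2, rt
Reagents that add atoms: none
Why: N-methylation and mild-base β-elimination of trimethylamine unveil the exocyclic methylene without a base strong enough to move the double bond into the ring.

Step 20
Reactants: 34 protected α-methylene lactone
Product: 35 target CNP0263298.1
Conditions: 48% aq HF, MeCN, 0 °C → rt
Reagents that add atoms: none
Why: Aqueous HF should cleave the hindered C11 silyl ether and hydrolyse the secondary/tertiary acetonide in one operation, and it avoids basic fluoride that could promote oxa-Michael addition to C16 or acyl shift to C3–OH.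

**Compound list**
1 | 3-[(tert-butyldimethylsilyl)oxy]propanal | O=CCCO[Si](C)(C)C(C)(C)C | starting material
2 | isopropenylmagnesium bromide | C=C(C)[Mg]Br | starting material
3 | (±)-5-[(tert-butyldimethylsilyl)oxy]-2-methylpent-1-en-3-ol | C=C(C)C(O)CCO[Si](C)(C)C(C)(C)C | intermediate
4 | (1R)-3-[(tert-butyldimethylsilyl)oxy]-1-[(2S)-2-methyloxiran-2-yl]propan-1-ol | CC(C)(C)[Si](C)(C)OCC[C@@H](O)[C@]1(C)CO1 | intermediate
5 | allylmagnesium bromide | C=CC[Mg]Br | starting material
6 | (3R,4S)-1-[(tert-butyldimethylsilyl)oxy]-4-methyloct-7-ene-3,4-diol | CC(C)(C)[Si](C)(C)OCC[C@@H](O)[C@@](C)(O)CCC=C | intermediate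
7 | acetonide silyl ether | CC(C)(C)[Si](C)(C)OCC[C@H]1OC(C)(C)O[C@@]1(C)CCC=C | intermediate
8 | acetonide alcohol | OCC[C@H]1OC(C)(C)O[C@@]1(C)CCC=C | intermediate
9 | methyl (triphenylphosphoranylidene)acetate | COC(=O)C=P(c1ccccc1)(c1ccccc1)c1ccccc1 | starting material
10 | C1 aldehyde | O=CC[C@H]1OC(C)(C)O[C@@]1(C)CCC=C | intermediate
11 | (E)-enoate, fragment L | COC(=O)/C=C/C[C@H]1OC(C)(C)O[C@@]1(C)CCC=C | intermediate
12 | 4-[(tert-butyldimethylsilyl)oxy]but-1-yne | C#CCCO[Si](C)(C)C(C)(C)C | starting material
13 | oxirane | C1CO1 | starting material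
14 | (E)-alkenyldimethylalane | C[Al](C)/C=C(\C)CCO[Si](C)(C)C(C)(C)C | intermediate
15 | lithium butyl(alkenyl)dimethylalanate | [Li+].CCCC[Al-](C)(C)/C=C(\C)CCO[Si](C)(C)C(C)(C)C | intermediate
16 | (3E)-6-[(tert-butyldimethylsilyl)oxy]-4-methylhex-3-en-1-ol | OCC/C=C(\C)CCO[Si](C)(C)C(C)(C)C | intermediate
17 | chloro silyl ether | ClCC/C=C(\C)CCO[Si](C)(C)C(C)(C)C | intermediate
18 | (3E)-6-chloro-3-methylhex-3-en-1-ol | ClCC/C=C(\C)CCO | intermediate
19 | (3E)-1-bromo-6-chloro-3-methylhex-3-ene, fragment R | ClCC/C=C(\C)CCBr | intermediate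
20 | Grignard reagent of 19 | ClCC/C=C(\C)CC[Mg]Br | intermediate
21 | conjugate adduct (1R) | COC(=O)C[C@H](CC/C(C)=C/CCCl)C[C@H]1OC(C)(C)O[C@@]1(C)CCC=C | intermediate
22 | (11S,12S)-epoxy ester | COC(=O)C[C@H](CC[C@]1(C)O[C@H]1CCCl)C[C@H]2OC(C)(C)O[C@@]2(C)CCC=C | intermediate
23 | (11S,12S)-epoxy acid | OC(=O)C[C@H](CC[C@]1(C)O[C@H]1CCCl)C[C@H]2OC(C)(C)O[C@@]2(C)CCC=C | intermediate
24 | (11S,12R)-hydroxy oxepanone | C1C(=O)O[C@](C)(CC[C@@H]1C[C@H]2OC(C)(C)O[C@@]2(C)CCC=C)[C@@H](O)CCCl | intermediate
25 | C11 silyl ether, C9 chloride | C1C(=O)O[C@](C)(CC[C@@H]1C[C@H]2OC(C)(C)O[C@@]2(C)CCC=C)[C@@H](O[Si](C)(C)C(C)(C)C)CCCl | intermediate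
26 | C9 iodide | C1C(=O)O[C@](C)(CC[C@@H]1C[C@H]2OC(C)(C)O[C@@]2(C)CCC=C)[C@@H](O[Si](C)(C)C(C)(C)C)CCI | intermediate
27 | (Z)-2-bromobut-2-ene | C/C=C(/C)Br | starting material
28 | C9 alkylzinc iodide | C1C(=O)O[C@](C)(CC[C@@H]1C[C@H]2OC(C)(C)O[C@@]2(C)CCC=C)[C@@H](O[Si](C)(C)C(C)(C)C)CC[Zn]I | intermediate
29 | metathesis precursor | C1C(=O)O[C@](C)(CC[C@@H]1C[C@H]2OC(C)(C)O[C@@]2(C)CCC=C)[C@@H](O[Si](C)(C)C(C)(C)C)CC/C(C)=C\C | intermediate
30 | macrocyclic lactone, Z C7=C8 | C1C(=O)O[C@]2(C)CC[C@@H]1C[C@H]3OC(C)(C)O[C@@]3(C)CC/C=C(/C)CC[C@@H]2O[Si](C)(C)C(C)(C)C | intermediate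
31 | lithium enolate of 30 | C1=C(O[Li])O[C@]2(C)CC[C@@H]1C[C@H]3OC(C)(C)O[C@@]3(C)CC/C=C(/C)CC[C@@H]2O[Si](C)(C)C(C)(C)C | intermediate
32 | Mannich base | CN(C)CC1C(=O)O[C@]2(C)CC[C@@H]1C[C@H]3OC(C)(C)O[C@@]3(C)CC/C=C(/C)CC[C@@H]2O[Si](C)(C)C(C)(C)C | intermediate
33 | trimethylammonium iodide | C[N+](C)(C)CC1C(=O)O[C@]2(C)CC[C@@H]1C[C@H]3OC(C)(C)O[C@@]3(C)CC/C=C(/C)CC[C@@H]2O[Si](C)(C)C(C)(C)C.[I-] | intermediate
34 | protected α-methylene lactone | C=C1C(=O)O[C@]2(C)CC[C@@H]1C[C@H]3OC(C)(C)O[C@@]3(C)CC/C=C(/C)CC[C@@H]2O[Si](C)(C)C(C)(C)C | intermediate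
35 | CNP0263298.1 | C=C1C(=O)O[C@]2(C)CC[C@@H]1C[C@@H](O)[C@@](C)(O)CC/C=C(/C)CC[C@@H]2O | target

**Step count:** 20 steps in total. The longest linear sequence is 16 steps (steps 1–6 and 11–20).

**Steps most likely to fail**

Step 17. The crowded catalyst may turn over slowly on the trisubstituted olefin, the C7 vinyl groups may homocouple, and the geometry may erode through exchange of the C8 olefin with ethylidene or propene. The fallback makes C8–C9 the last bond instead, with the geometry again preset. It sets out from 25, whose only olefin is the C7 vinyl group.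
- Ozonolysis (O3, CH2Cl2, −78 °C; PPh3) would give the C7 aldehyde F1.
- Stork–Zhao olefination with (1-iodoethyl)triphenylphosphonium iodide and NaN(SiMe3)2 (THF, −78 °C) would give the (Z)-iodoalkene F2, in which iodine is cis to C6.
- NaI in acetone would give the primary iodide F3.
- Zinc insertion at the alkyl iodide only (Zn, LiCl, THF, rt) would give the alkylzinc iodide F4.
- Slow addition of F4 to PdCl2(dppf) in THF at high dilution would close the ring by intramolecular Negishi coupling with retention and rejoin the route at 30.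

Step 13. Proton loss or hydride shift of the activated epoxide, intermolecular esterification, or loss of the acetonide may outrun the seven-membered closure. The fallback separates C–O bond formation at C12 from acylation and sets out from 22.
- Brief hydrolysis (HClO4 cat., THF–H2O, 0 °C) should open the epoxide at C12 with inversion to the anti diol ester F5.
- One equivalent of t-BuMe2SiOTf with 2,6-lutidine at −78 °C would silylate only the secondary C11–OH and give the silyl ether F6.
- LiOH would give the seco acid F7.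
- Shiina lactonisation (2-methyl-6-nitrobenzoic anhydride, DMAP, toluene, slow addition, heat) would acylate the tertiary C12–OH and rejoin the route at 25.

Step 11. Facial selectivity may be poor if the acetonide oxygens bind magnesium or copper, and 1,2-addition to the ester may compete. The fallback replaces catalyst control by an auxiliary and sets out from 8.
- Oxidation to 10 and Masamune–Roush olefination (LiCl, iPr2NEt, MeCN) with diethyl {2-oxo-2-[(4S)-2-oxo-4-phenyl-1,3-oxazolidin-3-yl]ethyl}phosphonate would give the N-enoyl imide F8.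
- Addition of 20 with CuBr·SMe2 (THF–Me2S, −40 °C) to the magnesium-chelated syn-s-cis imide, on the face away from the phenyl group, should give the (1R)-adduct F9.
- NaOMe in MeOH at 0 °C removes the auxiliary and rejoins the route at 21.

**Further compounds**
F1 | step 17 | C7 aldehyde | C1C(=O)O[C@](C)(CC[C@@H]1C[C@H]2OC(C)(C)O[C@@]2(C)CCC=O)[C@@H](O[Si](C)(C)C(C)(C)C)CCCl
F2 | step 17 | (Z)-iodoalkene, C9 chloride | C1C(=O)O[C@](C)(CC[C@@H]1C[C@H]2OC(C)(C)O[C@@]2(C)CC/C=C(/C)I)[C@@H](O[Si](C)(C)C(C)(C)C)CCCl
F3 | step 17 | (Z)-iodoalkene, C9 iodide | C1C(=O)O[C@](C)(CC[C@@H]1C[C@H]2OC(C)(C)O[C@@]2(C)CC/C=C(/C)I)[C@@H](O[Si](C)(C)C(C)(C)C)CCI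
F4 | step 17 | (Z)-iodoalkene, C9 alkylzinc iodide | C1C(=O)O[C@](C)(CC[C@@H]1C[C@H]2OC(C)(C)O[C@@]2(C)CC/C=C(/C)I)[C@@H](O[Si](C)(C)C(C)(C)C)CC[Zn]I
F5 | step 13 | (11S,12R)-diol ester | COC(=O)C[C@H](CC[C@@](C)(O)[C@@H](O)CCCl)C[C@H]1OC(C)(C)O[C@@]1(C)CCC=C
F6 | step 13 | C11 silyl ether of the diol ester | COC(=O)C[C@H](CC[C@@](C)(O)[C@@H](O[Si](C)(C)C(C)(C)C)CCCl)C[C@H]1OC(C)(C)O[C@@]1(C)CCC=C
F7 | step 13 | seco acid | OC(=O)C[C@H](CC[C@@](C)(O)[C@@H](O[Si](C)(C)C(C)(C)C)CCCl)C[C@H]1OC(C)(C)O[C@@]1(C)CCC=C
F8 | step 11 | N-enoyl (4S)-4-phenyloxazolidinone | O=C1OC[C@H](c2ccccc2)N1C(=O)/C=C/C[C@H]3OC(C)(C)O[C@@]3(C)CCC=C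
F9 | step 11 | (1R)-conjugate adduct imide | O=C1OC[C@H](c2ccccc2)N1C(=O)C[C@H](CC/C(C)=C/CCCl)C[C@H]3OC(C)(C)O[C@@]3(C)CCC=C
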